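**Retrosynthetic overview**
- All carbons come from two molecules of aldehyde 1 and one of diester 2: both exocyclic C=C bonds of the symmetric E,E-diacid 3 are cut by a double Stobbe disconnection (rings A and C arrive intact).
- Auxiliary 4 ties the two carboxyl groups of 3 into the eight-membered amide ester 5 (first ring); in the same operation a 6π photocyclisation (C1–C8a disconnection) through 6 closes ring B of 7 (second ring) and sets C1/C2 cis.
- Reductive removal of the bridge gives diol 8; the remaining C3=C4 bond is hydrogenated under direction of the C2 hydroxymethyl group (sets C3, compound 9).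
- Hydrogenolysis of the two benzyl ethers gives target 10.

Assumption: the target is the (1R,2R,3R) isomer (tetralin numbering, aryl-bearing carbon = C1; aryl cis to the C2 CH2OH, the two CH2OH groups trans), and the sense of induction of the (S)-prolinol bridge is taken by analogy with related podophyllotoxin-series photocyclisations, recalled rather than checked; if it proved opposite, (R)-prolinol would be used with nothing else changed.

**Route**

Step 1
Reactants: 1 4-(benzyloxy)-3-methoxybenzaldehyde (2 equiv); 2 diethyl succinate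
Product: 3 (2E,3E)-2,3-bis{[4-(benzyloxy)-3-methoxyphenyl]methylidene}butanedioic acid
Conditions: KOt-Bu (3.2 equiv), t-BuOH, reflux; then 2 M HCl
Reagents that add atoms: none
Why: Double Stobbe condensation: each ester enolate adds to 1, the aldol alkoxide lactonises onto the other ester, and E1cB opening of the paraconate gives the favoured E-arylidene carboxylate, so two rounds give the E,E-diacid directly; no stereocentre is formed.

Step 2
Reactants: 3 (2E,3E)-2,3-bis{[4-(benzyloxy)-3-methoxyphenyl]methylidene}butanedioic acid; 4 (S)-prolinol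
Product: 7 (1R,2R)-7-(benzyloxy)-1-[4-(benzyloxy)-3-methoxyphenyl]-6-methoxy-1,2-dihydronaphthalene-2,3-dicarboxylic acid cyclic 2-ester 3-amide of (S)-prolinol, via bridged amide ester 5 (not isolated), via 1,8a-dihydronaphthalene 6 (not isolated)
Conditions: DCC (2.2 equiv), DMAP (0.3 equiv), CH2Cl2 (5 mM), 25 °C; filter; hν (365 nm, flow), 30 °C, N2
Reagents that add atoms: none
Why: Proposed new method: carbodiimide double condensation (amide first, then DMAP-assisted eight-membered lactonisation) locks the E,E-diene of 5 in one helical sense under the (S)-prolinol bridge, 365 nm light then drives a conrotatory 6π-electrocyclisation from that helix onto the unhindered ortho position (para to OMe) to give 6 with H-1 cis to H-8a, and a thermal suprafacial [1,5]-hydrogen shift rearomatises ring A and places H-2 cis to H-1, so the bridging ring and ring B form in one pot and C1 and C2 are set as (1R,2R) with aryl and carboxyl cis; closest known reaction type: stepwise amino-alcohol bridging of bis(benzylidene)succinic acids followed by auxiliary-controlled 6π photocyclisation and [1,5]-H shift (exchange of the amide and ester positions in the product would be harmless because step 3 removes the bridge).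

Step 3
Reactants: 7 (1R,2R)-7-(benzyloxy)-1-[4-(benzyloxy)-3-methoxyphenyl]-6-methoxy-1,2-dihydronaphthalene-2,3-dicarboxylic acid cyclic 2-ester 3-amide of (S)-prolinol
Product: 8 [(1R,2R)-7-(benzyloxy)-1-[4-(benzyloxy)-3-methoxyphenyl]-6-methoxy-1,2-dihydronaphthalene-2,3-diyl]dimethanol
Conditions: LiBHEt3 (6 equiv), THF, −40 → 0 °C; then H2O
Reagents that add atoms: none
Why: Hydride reduction with acyl C–O and C–N cleavage: LiBHEt3 reduces the ester and (through the hemiaminal and the aldehyde) the tertiary amide to primary alcohols in a 1,2-sense and releases the auxiliary; C1 and C2 are untouched because the carbonyl at C2 is consumed faster than it enolises.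

Step 4
Reactants: 8 [(1R,2R)-7-(benzyloxy)-1-[4-(benzyloxy)-3-methoxyphenyl]-6-methoxy-1,2-dihydronaphthalene-2,3-diyl]dimethanol
Product: 9 [(1R,2R,3R)-7-(benzyloxy)-1-[4-(benzyloxy)-3-methoxyphenyl]-6-methoxy-1,2,3,4-tetrahydronaphthalene-2,3-diyl]dimethanol
Conditions: H2 (1 atm), [Ir(cod)(PCy3)(py)]PF6 (5 mol %), CH2Cl2, 25 °C
Reagents that add atoms: none
Why: Hydroxyl-directed homogeneous hydrogenation: the cationic iridium catalyst is bound by the C2 hydroxymethyl group (the in-plane C3 hydroxymethyl group acting as second donor) and delivers H2 to the trisubstituted styrenic C3=C4 bond on the face of that group, so H-3 ends cis to the C2 CH2OH and the new C3 stereocentre is R (2,3-trans); benzyl ethers are inert.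

Step 5
Reactants: 9 [(1R,2R,3R)-7-(benzyloxy)-1-[4-(benzyloxy)-3-methoxyphenyl]-6-methoxy-1,2,3,4-tetrahydronaphthalene-2,3-diyl]dimethanol
Product: 10 [(1R,2R,3R)-7-hydroxy-1-(4-hydroxy-3-methoxyphenyl)-6-methoxy-1,2,3,4-tetrahydronaphthalene-2,3-diyl]dimethanol
Conditions: H2 (1 atm), 10% Pd/C, EtOAc–MeOH, 25 °C
Reagents that add atoms: none
Why: Catalytic hydrogenolysis of the two aryl benzyl ethers frees both phenols; no stereocentre is touched.

**Compound list**
1 | 4-(benzyloxy)-3-methoxybenzaldehyde | COc1cc(C=O)ccc1OCc1ccccc1 | starting material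
2 | diethyl succinate | CCOC(=O)CCC(=O)OCC | starting material
3 | (2E,3E)-2,3-bis{[4-(benzyloxy)-3-methoxyphenyl]methylidene}butanedioic acid | OC(=O)/C(=C/c1ccc(OCc2ccccc2)c(OC)c1)C(=C/c1ccc(OCc2ccccc2)c(OC)c1)\C(O)=O | intermediate
4 | (S)-prolinol, [(2S)-pyrrolidin-2-yl]methanol | OC[C@@H]1CCCN1 | starting material
5 | (2E,3E)-2,3-bis{[4-(benzyloxy)-3-methoxyphenyl]methylidene}butanedioic acid cyclic 1-amide 4-ester of (S)-prolinol (eight-membered ring) | O=C1/C(=C/c2ccc(OCc3ccccc3)c(OC)c2)C(=C/c2ccc(OCc3ccccc3)c(OC)c2)\C(=O)OC[C@@H]2CCCN21 | intermediate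
6 | (1S,8aR)-7-(benzyloxy)-1-[4-(benzyloxy)-3-methoxyphenyl]-6-methoxy-1,8a-dihydronaphthalene-2,3-dicarboxylic acid cyclic 2-ester 3-amide of (S)-prolinol (H-1 and H-8a cis) | COc1cc([C@H]2C3=C(C=C4C=C(OC)C(OCc5ccccc5)=C[C@@H]24)C(=O)N5CCC[C@H]5COC3=O)ccc1OCc1ccccc1 | intermediate
7 | (1R,2R)-7-(benzyloxy)-1-[4-(benzyloxy)-3-methoxyphenyl]-6-methoxy-1,2-dihydronaphthalene-2,3-dicarboxylic acid cyclic 2-ester 3-amide of (S)-prolinol | COc1cc([C@@H]2c3cc(OCc4ccccc4)c(OC)cc3C=C5C(=O)N6CCC[C@H]6COC(=O)[C@H]25)ccc1OCc1ccccc1 | intermediate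
8 | [(1R,2R)-7-(benzyloxy)-1-[4-(benzyloxy)-3-methoxyphenyl]-6-methoxy-1,2-dihydronaphthalene-2,3-diyl]dimethanol | COc1cc([C@@H]2c3cc(OCc4ccccc4)c(OC)cc3C=C(CO)[C@@H]2CO)ccc1OCc1ccccc1 | intermediate
9 | [(1R,2R,3R)-7-(benzyloxy)-1-[4-(benzyloxy)-3-methoxyphenyl]-6-methoxy-1,2,3,4-tetrahydronaphthalene-2,3-diyl]dimethanol | COc1cc([C@@H]2c3cc(OCc4ccccc4)c(OC)cc3C[C@@H](CO)[C@@H]2CO)ccc1OCc1ccccc1 | intermediate
10 | [(1R,2R,3R)-7-hydroxy-1-(4-hydroxy-3-methoxyphenyl)-6-methoxy-1,2,3,4-tetrahydronaphthalene-2,3-diyl]dimethanol (CNP0179824.5) | COc1cc([C@@H]2c3cc(O)c(OC)cc3C[C@@H](CO)[C@@H]2CO)ccc1O | target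

**Step count and risks**
Total step count: 5. Longest linear sequence: 5 steps (1 and 2 → 3 → 7 → 8 → 9 → 10).

Most likely to fail, step 2 (one-pot bridging and photocyclisation; auxiliary control, E/Z photoisomerisation and the medium-ring closure may not survive telescoping). The fallback sets out from 3 and comes back at 8. Dehydrate 3 with Ac2O to the fulgide (3E,4E)-3,4-bis{[4-(benzyloxy)-3-methoxyphenyl]methylidene}oxolane-2,5-dione F1. Irradiate it at 365 nm to the racemic cis-7-(benzyloxy)-1-[4-(benzyloxy)-3-methoxyphenyl]-6-methoxy-1,2-dihydronaphthalene-2,3-dicarboxylic anhydride F2. Reduce with LiAlH4 at −20 °C to the racemic [7-(benzyloxy)-1-[4-(benzyloxy)-3-methoxyphenyl]-6-methoxy-1,2-dihydronaphthalene-2,3-diyl]dimethanol F3, then separate the enantiomers by preparative chromatography on a chiral phase to obtain 8, which re-enters at step 4.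

Second, step 3 (conjugate reduction of the unsaturated amide or epimerisation at C2 under the basic hydride). The fallback sets out from 7 and comes back at 8. HCl in methanol at 60 °C (ester methanolysis, N-to-O acyl shift, second methanolysis) gives dimethyl (1R,2R)-7-(benzyloxy)-1-[4-(benzyloxy)-3-methoxyphenyl]-6-methoxy-1,2-dihydronaphthalene-2,3-dicarboxylate F4. The non-basic hydride i-Bu2AlH in CH2Cl2 at −78 °C then reduces it in a clean 1,2-sense to 8.

Third, step 4 (the pseudo-axial aryl group on the same face may slow or misdirect the catalyst). The fallback sets out from 8 and comes back at 9. Catalytic hydrogenation is replaced by alkoxide-directed hydroalumination with LiAlH4 in refluxing THF. The 1,4-diol forms a cyclic dialkoxyaluminate held on the face of the C2 arm, hydride is delivered intramolecularly to C3, and the benzylic C4–Al bond is protonated on work-up. This makes no compound outside the list (F0).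

**Further compounds**
F1 | step 2 | (3E,4E)-3,4-bis{[4-(benzyloxy)-3-methoxyphenyl]methylidene}oxolane-2,5-dione | O=C1/C(=C/c2ccc(OCc3ccccc3)c(OC)c2)C(=C/c2ccc(OCc3ccccc3)c(OC)c2)\C(=O)O1
F2 | step 2 | racemic cis-7-(benzyloxy)-1-[4-(benzyloxy)-3-methoxyphenyl]-6-methoxy-1,2-dihydronaphthalene-2,3-dicarboxylic anhydride (1R,2R and 1S,2S) | COc1cc([C@@H]2c3cc(OCc4ccccc4)c(OC)cc3C=C5C(=O)OC(=O)[C@H]25)ccc1OCc1ccccc1.COc1cc([C@H]2c3cc(OCc4ccccc4)c(OC)cc3C=C5C(=O)OC(=O)[C@@H]25)ccc1OCc1ccccc1
F3 | step 2 | racemic cis-[7-(benzyloxy)-1-[4-(benzyloxy)-3-methoxyphenyl]-6-methoxy-1,2-dihydronaphthalene-2,3-diyl]dimethanol (1R,2R and 1S,2S) | COc1cc([C@@H]2c3cc(OCc4ccccc4)c(OC)cc3C=C(CO)[C@@H]2CO)ccc1OCc1ccccc1.COc1cc([C@H]2c3cc(OCc4ccccc4)c(OC)cc3C=C(CO)[C@H]2CO)ccc1OCc1ccccc1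
F4 | step 3 | dimethyl (1R,2R)-7-(benzyloxy)-1-[4-(benzyloxy)-3-methoxyphenyl]-6-methoxy-1,2-dihydronaphthalene-2,3-dicarboxylate | COc1cc([C@@H]2c3cc(OCc4ccccc4)c(OC)cc3C=C(C(=O)OC)[C@@H]2C(=O)OC)ccc1OCc1ccccc1
F0 | step 4 | none | none
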